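**Strategy.** Ring C is disconnected at O1–C2 and C3–C4. Both bonds are made in one aminocatalytic oxa-Michael/aldol condensation between a ring-A salicylaldehyde (free O1–H ortho to the C4 formyl carbon) and a 4-(benzyloxy)cinnamaldehyde, whose β- and α-carbons become C2 and C3; its formyl group is a traceless handle. The step exploits the 1,4-relationship of phenolic O1 and carbonyl C4 across the C2(aryl)–C3 unit of the pyranone ring and sets C2 by catalyst control. The C3–OH/C4=O ketol is then unveiled by dihydroxylation, oxidation and retro-Claisen loss of the formyl carbon; C3 follows C2 (trans).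

Key step: step 6

Remark: ring atoms carry flavonoid numbers (O1, C2, C3, C4, C4a, C5–C8, C8a). The sense of induction in step 3 cannot be predicted with certainty for this substrate; the ligand enantiomer that delivers the R centre is used.

Step 1
Reactants: 1 3,5-bis(benzyloxy)phenol
Product: 2 3,5-bis(benzyloxy)-4-bromophenol
Conditions: NBS (1.0 equiv), MeCN, −30 °C → 0 °C
Reagents that add atoms: N-bromosuccinimide, O=C1CCC(=O)N1Br
Why: Electrophilic aromatic bromination, in which the position para to OH and flanked by both benzyloxy groups should react first (as in the para-selective Vilsmeier formylation of 3,5-dialkoxyphenols), any ortho isomer being removed by chromatography.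

Step 2
Reactants: 2 3,5-bis(benzyloxy)-4-bromophenol; 3 1-[4-(benzyloxy)phenyl]ethan-1-one
Product: 5 3,5-bis(benzyloxy)-4-{1-[4-(benzyloxy)phenyl]ethenyl}phenol, via tosylhydrazone 4 (not isolated)
Conditions: 3, TsNHNH2, dioxane, 80 °C; then 2, Pd2(dba)3/XPhos, LiOt-Bu (3.5 equiv), 100 °C
Reagents that add atoms: none
Why: Barluenga coupling, in which the hydrazone gives the diazo compound, the ArPd–carbene undergoes migratory insertion and β-hydride elimination from the methyl group leaves only the 1,1-diarylethene; XPhos is chosen for the electron-rich, di-ortho-substituted bromide.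

Step 3
Reactants: 5 3,5-bis(benzyloxy)-4-{1-[4-(benzyloxy)phenyl]ethenyl}phenol
Product: 6 3,5-bis(benzyloxy)-4-{(1R)-1-[4-(benzyloxy)phenyl]ethyl}phenol
Conditions: [Ir(cod)(P,N*)]BArF (ThrePHOX or phosphite–oxazoline type, 2 mol%), H2 (50 bar), CH2Cl2, rt
Reagents that add atoms: none
Why: Ir–N,P-catalysed asymmetric hydrogenation of a 1,1-diarylethene, the new centre being set by catalyst control that rests on the steric difference between the twisted 2,6-bis(benzyloxy)aryl ring and the coplanar 4-benzyloxyphenyl ring; benzyl ethers are inert.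

Step 4
Reactants: 6 3,5-bis(benzyloxy)-4-{(1R)-1-[4-(benzyloxy)phenyl]ethyl}phenol
Product: 7 2,4-bis(benzyloxy)-3-{(1R)-1-[4-(benzyloxy)phenyl]ethyl}-6-hydroxybenzaldehyde
Conditions: MgCl2, Et3N, (CH2O)n, MeCN, reflux
Reagents that add atoms: paraformaldehyde (formaldehyde), C=O
Why: Casnati–Skattebøl ortho-formylation through the magnesium phenoxide; the two positions ortho to OH are equivalent by symmetry, so only one regioisomer can form, with O1–H free and 5-O/7-O benzylated, and the mild base leaves the diarylmethine centre untouched.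

Step 5
Reactants: 8 4-(benzyloxy)benzaldehyde
Product: 9 (2E)-3-[4-(benzyloxy)phenyl]prop-2-enal
Conditions: Ph3P=CHCHO, toluene, 80 °C
Reagents that add atoms: (triphenylphosphoranylidene)acetaldehyde, O=CC=P(c1ccccc1)(c1ccccc1)c1ccccc1
Why: Wittig olefination with the stabilised formylmethylene ylide should give the (E)-enal.

Step 6
Reactants: 7 2,4-bis(benzyloxy)-3-{(1R)-1-[4-(benzyloxy)phenyl]ethyl}-6-hydroxybenzaldehyde; 9 (2E)-3-[4-(benzyloxy)phenyl]prop-2-enal
Product: 10 (2R)-5,7-bis(benzyloxy)-2-[4-(benzyloxy)phenyl]-6-{(1R)-1-[4-(benzyloxy)phenyl]ethyl}-2H-chromene-3-carbaldehyde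
Conditions: (S)-α,α-diphenylprolinol TMS ether (20 mol%), 2-nitrobenzoic acid (20 mol%), 4 Å MS, toluene, rt
Reagents that add atoms: none
Why: The (S)-prolinol ether converts 9 into an E-iminium ion; the phenolic O1–H of 7 adds to its β-carbon (future C2) from the face not shielded by the CPh2(OTMS) group, the enamine so formed attacks the neighbouring formyl carbon (future C4) with its α-carbon (future C3), and dehydration and hydrolysis release the catalyst and enal 10. The closest known reaction is the diarylprolinol silyl ether-catalysed tandem oxa-Michael/aldol condensation of salicylaldehydes with cinnamaldehydes to 2-aryl-2H-chromene-3-carbaldehydes. The pyran ring closes in the intramolecular aldol step, a 6-(enolexo)-exo-trig cyclisation that follows the intermolecular O1–C2 bond formation. The only new stereocentre, C2, is set by catalyst control (Si-face attack on the iminium ion, expected 2R); the remote side-chain centre should have no influence. The step needs O1 to react in preference to every other oxygen and to the nucleophilic C8 position: O1 is the only free phenol, it sits ortho to the formyl group, and the reversible oxa-Michael addition is drained by the irreversible dehydration that only the O1 adduct can undergo.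

Step 7
Reactants: 10 (2R)-5,7-bis(benzyloxy)-2-[4-(benzyloxy)phenyl]-6-{(1R)-1-[4-(benzyloxy)phenyl]ethyl}-2H-chromene-3-carbaldehyde
Product: 11 (2R,3S,4S)-5,7-bis(benzyloxy)-2-[4-(benzyloxy)phenyl]-6-{(1R)-1-[4-(benzyloxy)phenyl]ethyl}-3,4-dihydroxy-3,4-dihydro-2H-chromene-3-carbaldehyde
Conditions: OsO4 (5 mol%), NMO, citric acid, t-BuOH/acetone/H2O, rt
Reagents that add atoms: osmium tetroxide, O=[Os](=O)(=O)=O (catalytic oxygen carrier); N-methylmorpholine N-oxide, C[N+]1([O-])CCOCC1; water, O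
Why: Upjohn syn-dihydroxylation of the enal C3=C4 bond under citric acid buffering; OsO4 should add anti to the pseudo-axial 2-aryl group (substrate control from C2), placing the C3 oxygen trans to that group.

Step 8
Reactants: 11 (2R,3S,4S)-5,7-bis(benzyloxy)-2-[4-(benzyloxy)phenyl]-6-{(1R)-1-[4-(benzyloxy)phenyl]ethyl}-3,4-dihydroxy-3,4-dihydro-2H-chromene-3-carbaldehyde
Product: 13 (2R,3R)-5,7-bis(benzyloxy)-2-[4-(benzyloxy)phenyl]-6-{(1R)-1-[4-(benzyloxy)phenyl]ethyl}-3-hydroxy-2,3-dihydro-4H-chromen-4-one, via keto aldehyde 12 (not isolated)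
Conditions: DMP, CH2Cl2, 0 °C → rt; crude 12, then K2CO3 (0.3 equiv), MeOH, 0 °C
Reagents that add atoms: none
Why: Dess–Martin oxidation of the benzylic C4 carbinol gives a non-enolisable α-hydroxy-β-keto aldehyde, which loses its formyl group to methoxide by retro-Claisen cleavage; the enediolate is protonated at C3 to the favoured 2,3-trans ketol, so C3 follows the fixed C2 centre.

Step 9
Reactants: 13 (2R,3R)-5,7-bis(benzyloxy)-2-[4-(benzyloxy)phenyl]-6-{(1R)-1-[4-(benzyloxy)phenyl]ethyl}-3-hydroxy-2,3-dihydro-4H-chromen-4-one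
Product: 14 (2R,3R)-3,5,7-trihydroxy-2-(4-hydroxyphenyl)-6-[(1R)-1-(4-hydroxyphenyl)ethyl]-2,3-dihydro-4H-chromen-4-one
Conditions: H2 (1 atm), 10% Pd/C, EtOAc/MeOH, rt
Reagents that add atoms: none
Why: Hydrogenolysis of the four aryl benzyl ethers under neutral conditions, which the aryl ketone, the C2–O1 bond and the three stereocentres should survive, as in standard debenzylations of dihydroflavonols.

**Compound list**

1 | 3,5-bis(benzyloxy)phenol | Oc1cc(OCc2ccccc2)cc(OCc2ccccc2)c1 | starting material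
2 | 3,5-bis(benzyloxy)-4-bromophenol | Oc1cc(OCc2ccccc2)c(Br)c(OCc2ccccc2)c1 | intermediate
3 | 1-[4-(benzyloxy)phenyl]ethan-1-one | CC(=O)c1ccc(OCc2ccccc2)cc1 | starting material
4 | N'-{(1E)-1-[4-(benzyloxy)phenyl]ethylidene}-4-methylbenzenesulfonohydrazide (tosylhydrazone of 3) | C/C(c1ccc(OCc2ccccc2)cc1)=N\NS(=O)(=O)c1ccc(C)cc1 | intermediate (not isolated)
5 | 3,5-bis(benzyloxy)-4-{1-[4-(benzyloxy)phenyl]ethenyl}phenol | C=C(c1ccc(OCc2ccccc2)cc1)c1c(OCc2ccccc2)cc(O)cc1OCc1ccccc1 | intermediate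
6 | 3,5-bis(benzyloxy)-4-{(1R)-1-[4-(benzyloxy)phenyl]ethyl}phenol | C[C@H](c1ccc(OCc2ccccc2)cc1)c1c(OCc2ccccc2)cc(O)cc1OCc1ccccc1 | intermediate
7 | 2,4-bis(benzyloxy)-3-{(1R)-1-[4-(benzyloxy)phenyl]ethyl}-6-hydroxybenzaldehyde | C[C@H](c1ccc(OCc2ccccc2)cc1)c1c(OCc2ccccc2)cc(O)c(C=O)c1OCc1ccccc1 | intermediate
8 | 4-(benzyloxy)benzaldehyde | O=Cc1ccc(OCc2ccccc2)cc1 | starting material
9 | (2E)-3-[4-(benzyloxy)phenyl]prop-2-enal | O=C/C=C/c1ccc(OCc2ccccc2)cc1 | intermediate
10 | (2R)-5,7-bis(benzyloxy)-2-[4-(benzyloxy)phenyl]-6-{(1R)-1-[4-(benzyloxy)phenyl]ethyl}-2H-chromene-3-carbaldehyde | C[C@H](c1ccc(OCc2ccccc2)cc1)c1c(OCc2ccccc2)cc2c(c1OCc1ccccc1)C=C(C=O)[C@@H](c1ccc(OCc3ccccc3)cc1)O2 | intermediate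
11 | (2R,3S,4S)-5,7-bis(benzyloxy)-2-[4-(benzyloxy)phenyl]-6-{(1R)-1-[4-(benzyloxy)phenyl]ethyl}-3,4-dihydroxy-3,4-dihydro-2H-chromene-3-carbaldehyde (3-OH and 4-OH cis, both trans to the 2-aryl group) | C[C@H](c1ccc(OCc2ccccc2)cc1)c1c(OCc2ccccc2)cc2c(c1OCc1ccccc1)[C@H](O)[C@@](O)(C=O)[C@@H](c1ccc(OCc3ccccc3)cc1)O2 | intermediate
12 | (2R,3S)-5,7-bis(benzyloxy)-2-[4-(benzyloxy)phenyl]-6-{(1R)-1-[4-(benzyloxy)phenyl]ethyl}-3-hydroxy-4-oxo-3,4-dihydro-2H-chromene-3-carbaldehyde | C[C@H](c1ccc(OCc2ccccc2)cc1)c1c(OCc2ccccc2)cc2c(c1OCc1ccccc1)C(=O)[C@@](O)(C=O)[C@@H](c1ccc(OCc3ccccc3)cc1)O2 | intermediate (not isolated)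
13 | (2R,3R)-5,7-bis(benzyloxy)-2-[4-(benzyloxy)phenyl]-6-{(1R)-1-[4-(benzyloxy)phenyl]ethyl}-3-hydroxy-2,3-dihydro-4H-chromen-4-one | C[C@H](c1ccc(OCc2ccccc2)cc1)c1c(OCc2ccccc2)cc2c(c1OCc1ccccc1)C(=O)[C@H](O)[C@@H](c1ccc(OCc3ccccc3)cc1)O2 | intermediate
14 | (2R,3R)-3,5,7-trihydroxy-2-(4-hydroxyphenyl)-6-[(1R)-1-(4-hydroxyphenyl)ethyl]-2,3-dihydro-4H-chromen-4-one | C[C@H](c1ccc(O)cc1)c1c(O)cc2c(c1O)C(=O)[C@H](O)[C@@H](c1ccc(O)cc1)O2 | target

**Step count.** Total steps: 9. Longest linear sequence: 8 steps (1, 2, 3, 4, 6, 7, 8, 9).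

**Steps most likely to fail**

Step 6. The aldol closure onto the hindered, electron-rich formyl group of 7 may be slow, so that the reversible oxa-Michael adduct reverts, Friedel–Crafts C-alkylation of ring A at C8 by the iminium ion competes, or facial control at C2 erodes. The fallback sets out from 6 and returns at 13 by the classical chalcone-epoxide construction. Ortho-acetylation of 6 (Ac2O, BF3·OEt2) should give 1-{2,4-bis(benzyloxy)-3-[(1R)-1-(4-benzyloxyphenyl)ethyl]-6-hydroxyphenyl}ethan-1-one F1. Protection (NaH, MOMCl) gives its methoxymethyl ether F2. Claisen–Schmidt condensation with 8 (KOH, EtOH) gives the (E)-chalcone F3. Juliá–Colonna epoxidation (poly-L-leucine, urea–H2O2, DBU, THF) gives the (2R,3S)-epoxy ketone F4. HCl/MeOH then removes the MOM group and lets O1 open the epoxide at the benzylic carbon with inversion, giving 13.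

Step 3. Facial discrimination of the 1,1-diarylethene may be poor or of the wrong sense, and the acidic iridium hydride may trigger cationic oligomerisation of the very electron-rich alkene. The fallback sets out from 5 and returns at 6 by an ionic route: chiral phosphoric acid-catalysed transfer hydrogenation with a Hantzsch ester, in which protonation of 5 gives the ring-A para-quinone methide and hydride is delivered inside the chiral phosphate ion pair. This fallback makes no new compound (F0).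

Step 7. Osmylation of the electron-poor, hindered trisubstituted enal may stall, and the β-hydroxy aldehyde 11 may undergo retro-aldol cleavage of the C3–C4 bond. The fallback sets out from 10 and returns at 12, and from there to 13 by the second stage of step 8. Weitz–Scheffer epoxidation (H2O2, NaOH, MeOH, 0 °C) should give the 3,4-epoxy-3-carbaldehyde F5 with the epoxide anti to the 2-aryl group. Acid-promoted opening at benzylic C4 by DMSO followed by Kornblum-type elimination (DMSO, cat. TfOH; then Et3N) then gives 12.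

**Further compounds**

F1 | step 6 | 1-{2,4-bis(benzyloxy)-3-[(1R)-1-(4-benzyloxyphenyl)ethyl]-6-hydroxyphenyl}ethan-1-one | C[C@H](c1ccc(OCc2ccccc2)cc1)c1c(OCc2ccccc2)cc(O)c(C(C)=O)c1OCc1ccccc1
F2 | step 6 | 1-{2,4-bis(benzyloxy)-3-[(1R)-1-(4-benzyloxyphenyl)ethyl]-6-(methoxymethoxy)phenyl}ethan-1-one | C[C@H](c1ccc(OCc2ccccc2)cc1)c1c(OCc2ccccc2)cc(OCOC)c(C(C)=O)c1OCc1ccccc1
F3 | step 6 | (2E)-1-{2,4-bis(benzyloxy)-3-[(1R)-1-(4-benzyloxyphenyl)ethyl]-6-(methoxymethoxy)phenyl}-3-[4-(benzyloxy)phenyl]prop-2-en-1-one | C[C@H](c1ccc(OCc2ccccc2)cc1)c1c(OCc2ccccc2)cc(OCOC)c(C(=O)/C=C/c2ccc(OCc3ccccc3)cc2)c1OCc1ccccc1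
F4 | step 6 | {2,4-bis(benzyloxy)-3-[(1R)-1-(4-benzyloxyphenyl)ethyl]-6-(methoxymethoxy)phenyl}{(2R,3S)-3-[4-(benzyloxy)phenyl]oxiran-2-yl}methanone | C[C@H](c1ccc(OCc2ccccc2)cc1)c1c(OCc2ccccc2)cc(OCOC)c(C(=O)[C@@H]2O[C@H]2c2ccc(OCc3ccccc3)cc2)c1OCc1ccccc1
F0 | step 3 | none | none
F5 | step 7 | (2R)-5,7-bis(benzyloxy)-2-[4-(benzyloxy)phenyl]-6-{(1R)-1-[4-(benzyloxy)phenyl]ethyl}-3,4-epoxy-3,4-dihydro-2H-chromene-3-carbaldehyde (epoxide anti to the 2-aryl group) | C[C@H](c1ccc(OCc2ccccc2)cc1)c1c(OCc2ccccc2)cc2c(c1OCc1ccccc1)[C@@H]1O[C@]1(C=O)[C@@H](c1ccc(OCc3ccccc3)cc1)O2
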